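The plan disconnects the O–C8 bond of the 2,5-dihydrofuran (O, C5, C6, C7, C8; carotenoid numbering) and reads the array C5(O)–C6=C7–C8 as the product of an exocyclic α-hydroxyallene, C5(OH)–C6=C7=C8. A gold-catalysed 5-endo cycloisomerisation closes this ring, the last one of the skeleton, and converts the allene axis into the C8 stereocentre in one operation. The precursor is an allenic C15 ester whose ring (C3, C5) comes from (4R,6R)-actinol by Sharpless epoxidation and whose axis is set by anti SN2′ hydrogenolysis of an alkynyl epoxide. The C12 polyene tail, from the C10 dialdehyde, is added afterwards by Wittig olefination.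

Key step: step 11

Remark: carotenoid numbering (ring C1–C6, chain C7–C15 and C15′–C10′) is used in the reasoning; (4R,6R)-actinol and 2,7-dimethylocta-2,4,6-trienedial are taken as commercial carotenoid building blocks.

Step 1
Reactants: 1 (4R,6R)-4-hydroxy-2,2,6-trimethylcyclohexan-1-one ((4R,6R)-actinol)
Product: 2 (4R,6R)-4-[(tert-butyldimethylsilyl)oxy]-2,2,6-trimethylcyclohexan-1-one
Conditions: TBSCl, imidazole, DMF, rt
Reagents that add atoms: tert-butyldimethylsilyl chloride, CC(C)(C)[Si](C)(C)Cl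
Why: Silyl ether protection of the secondary alcohol masks O3 for the enolate chemistry and later keeps it from acting as a nucleophile, and no stereocentre is touched.

Step 2
Reactants: 2 (4R,6R)-4-[(tert-butyldimethylsilyl)oxy]-2,2,6-trimethylcyclohexan-1-one
Product: 4 (4R)-4-[(tert-butyldimethylsilyl)oxy]-2,6,6-trimethylcyclohex-1-en-1-yl trifluoromethanesulfonate, via lithium enolate 3 (not isolated)
Conditions: LiN(iPr)2, THF, −78 °C; PhNTf2, −78 °C to rt
Reagents that add atoms: N-phenylbis(trifluoromethanesulfonimide), O=S(=O)(N(c1ccccc1)S(=O)(=O)C(F)(F)F)C(F)(F)F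
Why: The ketone can enolise only toward the methine carbon because the other α-carbon is quaternary, so O-triflation of the enolate should give the tetrasubstituted enol triflate, the methyl-bearing stereocentre being erased on purpose.

Step 3
Reactants: 4 (4R)-4-[(tert-butyldimethylsilyl)oxy]-2,6,6-trimethylcyclohex-1-en-1-yl trifluoromethanesulfonate
Product: 5 methyl (4R)-4-[(tert-butyldimethylsilyl)oxy]-2,6,6-trimethylcyclohex-1-ene-1-carboxylate
Conditions: Pd(OAc)2 (5 mol %), PPh3, CO (1 atm), MeOH, Et3N, DMF, 60 °C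
Reagents that add atoms: carbon monoxide, [C-]#[O+]; methanol, CO
Why: Palladium-catalysed alkoxycarbonylation of the enol triflate (oxidative addition, CO insertion, methanolysis) should install C7 at the hindered ring position.

Step 4
Reactants: 5 methyl (4R)-4-[(tert-butyldimethylsilyl)oxy]-2,6,6-trimethylcyclohex-1-ene-1-carboxylate
Product: 6 [(4R)-4-[(tert-butyldimethylsilyl)oxy]-2,6,6-trimethylcyclohex-1-en-1-yl]methanol
Conditions: iBu2AlH, CH2Cl2, −78 to 0 °C
Reagents that add atoms: none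
Why: 1,2-Reduction of the enoate by the aluminium hydride should give the primary allylic alcohol needed to direct the epoxidation.

Step 5
Reactants: 6 [(4R)-4-[(tert-butyldimethylsilyl)oxy]-2,6,6-trimethylcyclohex-1-en-1-yl]methanol
Product: 7 [(1R,4S,6R)-4-[(tert-butyldimethylsilyl)oxy]-2,2,6-trimethyl-7-oxabicyclo[4.1.0]heptan-1-yl]methanol (epoxide anti to the silyloxy group)
Conditions: Ti(OiPr)4 (20 mol %), D-(−)-diethyl tartrate (25 mol %), t-BuOOH, 4 Å MS, CH2Cl2, −20 °C
Reagents that add atoms: tert-butyl hydroperoxide, CC(C)(C)OO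
Why: In this Sharpless asymmetric epoxidation the titanium D-(−)-tartrate complex should deliver oxygen under reagent control to the alkene face anti to the C3 silyloxy group, which sets C5 (R) and the trans relation of O5 to O3 that a peracid would not give reliably.

Step 6
Reactants: 7 [(1R,4S,6R)-4-[(tert-butyldimethylsilyl)oxy]-2,2,6-trimethyl-7-oxabicyclo[4.1.0]heptan-1-yl]methanol
Product: 8 (1S,4S,6R)-4-[(tert-butyldimethylsilyl)oxy]-2,2,6-trimethyl-7-oxabicyclo[4.1.0]heptane-1-carbaldehyde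
Conditions: Dess–Martin periodinane, pyridine, CH2Cl2, 0 °C to rt
Reagents that add atoms: none
Why: The buffered Dess–Martin oxidation should convert the primary alcohol into the aldehyde without opening the epoxide, and the α-carbon is quaternary so nothing can epimerise.

Step 7
Reactants: 8 (1S,4S,6R)-4-[(tert-butyldimethylsilyl)oxy]-2,2,6-trimethyl-7-oxabicyclo[4.1.0]heptane-1-carbaldehyde
Product: 9 tert-butyl{[(1R,3S,6R)-6-ethynyl-1,5,5-trimethyl-7-oxabicyclo[4.1.0]heptan-3-yl]oxy}dimethylsilane (ethynyl oxirane, ring stereochemistry as in 7)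
Conditions: dimethyl (1-diazo-2-oxopropyl)phosphonate, K2CO3, MeOH, 0 °C to rt
Reagents that add atoms: dimethyl (1-diazo-2-oxopropyl)phosphonate, CC(=O)C(=[N+]=[N-])P(=O)(OC)OC
Why: Seyferth–Gilbert homologation in the Ohira–Bestmann variant should turn the non-enolisable aldehyde into the terminal alkyne (new carbon C8) under mild base that leaves the epoxide intact.

Step 8
Reactants: 10 ethyl acetoacetate
Product: 11 ethyl (2E)-3-{[(trifluoromethyl)sulfonyl]oxy}but-2-enoate
Conditions: Tf2O, aq. Me4NOH, hexanes, 5 °C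
Reagents that add atoms: trifluoromethanesulfonic anhydride, O=S(=O)(OS(=O)(=O)C(F)(F)F)C(F)(F)F
Why: O-Triflation of the non-chelated tetramethylammonium enolate should give the (E)-enol triflate with the triflate trans to the ester, which fixes the later C9=C10 geometry.

Step 9
Reactants: 9 ethynyl oxirane; 11 ethyl (2E)-3-{[(trifluoromethyl)sulfonyl]oxy}but-2-enoate
Product: 12 ethyl (2E)-5-[(1R,4S,6R)-4-[(tert-butyldimethylsilyl)oxy]-2,2,6-trimethyl-7-oxabicyclo[4.1.0]heptan-1-yl]-3-methylpent-2-en-4-ynoate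
Conditions: Pd(PPh3)4 (5 mol %), CuI (10 mol %), Et3N, THF, rt
Reagents that add atoms: none
Why: Sonogashira coupling of the terminal alkyne with the activated vinyl triflate should form the C8–C9 bond with retention of the (E) geometry.

Step 10
Reactants: 12 ethyl (2E)-5-[(1R,4S,6R)-4-[(tert-butyldimethylsilyl)oxy]-2,2,6-trimethyl-7-oxabicyclo[4.1.0]heptan-1-yl]-3-methylpent-2-en-4-ynoate
Product: 13 ethyl (2E)-5-[(2R,4S)-4-[(tert-butyldimethylsilyl)oxy]-2-hydroxy-2,6,6-trimethylcyclohexylidene]-3-methylpenta-2,4-dienoate with the (S)-configured allene axis (H8 anti and C9 syn to the C5–O bond)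
Conditions: Pd2(dba)3·CHCl3 (2.5 mol %), PBu3 (10 mol %), HCO2H, Et3N (excess), THF, rt
Reagents that add atoms: none
Why: In this Tsuji-type formate hydrogenolysis of a propargylic epoxide, zerovalent palladium should attack C8 anti to the C6–O bond (SN2′ ionisation) and the hydride from formate is then passed to C8 from the metal with retention, so H8 ends anti and C9 syn to the C5–O bond, which defines the (S) axis while C5 keeps its oxygen and configuration.

Step 11
Reactants: 13 allenol ester with the (S) allene axis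
Product: 15 ethyl (2E)-3-[(2R,6S,7aR)-6-[(tert-butyldimethylsilyl)oxy]-4,4,7a-trimethyl-2,4,5,6,7,7a-hexahydro-1-benzofuran-2-yl]but-2-enoate, via alkenylgold intermediate 14 (not isolated)
Conditions: Ph3PAuCl (2 mol %), AgBF4 (2 mol %), toluene, 0 °C to rt
Reagents that add atoms: none
Why: The cationic Ph3PAu+ fragment coordinates the C7=C8 π-bond of the allene on the side away from the C5 hydroxyl, O5 adds to C8 (anti oxyauration) to give alkenylgold 14, and protodeauration at C7 releases 15 and the catalyst. The closest known reaction type is the gold- or silver-catalysed cycloisomerisation of α-hydroxyallenes to 2,5-dihydrofurans. The dihydrofuran ring (O, C5, C6, C7, C8) is closed in the 5-endo-trig mode by formation of the O–C8 bond. The new stereocentre C8 is controlled by axis-to-centre chirality transfer: O5 can reach C8 only within the plane of C1, C6 and C5, so the two C8 substituents that stand above and below this plane in the allene stay there, and C9, which lies on the face of the C5–O bond in 13, ends trans to the C5 methyl group, which is the (8R) configuration. The step needs O5 as the only nucleophile and no ionisation of the new allylic C8–O bond; the silyl ether at O3 prevents 3,6-ether formation and the electron-poor enoate at C9=C10 disfavours a C8 cation, a Nazarov-type closure of the vinylallene and epimerisation.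

Step 12
Reactants: 15 furanoid C15 ester
Product: 16 (2E)-3-[(2R,6S,7aR)-6-[(tert-butyldimethylsilyl)oxy]-4,4,7a-trimethyl-2,4,5,6,7,7a-hexahydro-1-benzofuran-2-yl]but-2-en-1-ol
Conditions: iBu2AlH, CH2Cl2, −78 °C
Reagents that add atoms: none
Why: 1,2-Reduction of the enoate should give the allylic alcohol at C11 while the ring ether and the silyl ether stay inert.

Step 13
Reactants: 16 furanoid C15 allylic alcohol
Product: 17 (2E)-3-[(2R,6S,7aR)-6-[(tert-butyldimethylsilyl)oxy]-4,4,7a-trimethyl-2,4,5,6,7,7a-hexahydro-1-benzofuran-2-yl]but-2-enal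
Conditions: MnO2, CH2Cl2, rt
Reagents that add atoms: none
Why: Neutral, chemoselective allylic oxidation should give the (E)-enal without touching C8.

Step 14
Reactants: 18 (2E,4E,6E)-2,7-dimethylocta-2,4,6-trienedial; 19 triethyl phosphonoacetate
Product: 21 ethyl (2E,4E,6E,8E)-4,9-dimethyl-10-oxodeca-2,4,6,8-tetraenoate, via sodium phosphonate carbanion 20 (not isolated)
Conditions: 19, NaH, THF, 0 °C; added to 18 (3 equiv), 0 °C to rt
Reagents that add atoms: none
Why: Horner–Wadsworth–Emmons mono-olefination of the symmetrical dialdehyde used in excess should give the (E)-enoate, and unreacted 18 can be recovered.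

Step 15
Reactants: 21 ethyl (2E,4E,6E,8E)-4,9-dimethyl-10-oxodeca-2,4,6,8-tetraenoate
Product: 22 ethyl (2E,4E,6E,8E)-10-hydroxy-4,9-dimethyldeca-2,4,6,8-tetraenoate
Conditions: NaBH4, EtOH, 0 °C
Reagents that add atoms: none
Why: Borohydride should reduce the aldehyde chemoselectively in the presence of the conjugated ester.

Step 16
Reactants: 22 ethyl (2E,4E,6E,8E)-10-hydroxy-4,9-dimethyldeca-2,4,6,8-tetraenoate
Product: 23 [(2E,4E,6E,8E)-10-ethoxy-2,7-dimethyl-10-oxodeca-2,4,6,8-tetraen-1-yl]triphenylphosphonium bromide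
Conditions: PPh3·HBr, CH2Cl2, rt
Reagents that add atoms: triphenylphosphine hydrobromide, [PH+](c1ccccc1)(c1ccccc1)c1ccccc1.[Br-]
Why: Acid-mediated substitution of the primary allylic alcohol by triphenylphosphine should give the phosphonium salt at the terminal carbon (the future C12).

Step 17
Reactants: 17 furanoid C15 aldehyde; 23 C12 phosphonium bromide
Product: 25 ethyl (2E,4E,6E,8E,10E,12E)-13-[(2R,6S,7aR)-6-[(tert-butyldimethylsilyl)oxy]-4,4,7a-trimethyl-2,4,5,6,7,7a-hexahydro-1-benzofuran-2-yl]-4,9-dimethyltetradeca-2,4,6,8,10,12-hexaenoate, via phosphorus ylide 24 (not isolated)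
Conditions: 23, NaOEt (1 equiv), EtOH/CH2Cl2, 0 °C; 17, 0 °C to rt; then EtOAc, 60 °C
Reagents that add atoms: none
Why: Wittig olefination with the conjugated, ester-stabilised ylide should form C11=C12 mainly as the (E) alkene, and the hindered (11Z) isomer is expected to isomerise on gentle heating.

Step 18
Reactants: 25 C27 ester
Product: 26 (2E,4E,6E,8E,10E,12E)-13-[(2R,6S,7aR)-6-[(tert-butyldimethylsilyl)oxy]-4,4,7a-trimethyl-2,4,5,6,7,7a-hexahydro-1-benzofuran-2-yl]-4,9-dimethyltetradeca-2,4,6,8,10,12-hexaen-1-ol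
Conditions: iBu2AlH, THF, −78 °C
Reagents that add atoms: none
Why: 1,2-Reduction of the polyenoate at low temperature in a donor solvent should give the C10′ allylic alcohol while sparing the acid-labile allylic ether at C8.

Step 19
Reactants: 26 C27 silyl ether
Product: 27 (2E,4E,6E,8E,10E,12E)-13-[(2R,6S,7aR)-6-hydroxy-4,4,7a-trimethyl-2,4,5,6,7,7a-hexahydro-1-benzofuran-2-yl]-4,9-dimethyltetradeca-2,4,6,8,10,12-hexaen-1-ol ((3S,5R,8R)-5,8-epoxy-5,8-dihydro-10′-apo-β-carotene-3,10′-diol, CNP0263491.1)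
Conditions: Bu4NF, THF, 0 °C to rt
Reagents that add atoms: none
Why: Fluoride cleavage of the silyl ether under non-acidic conditions should free the 3-hydroxyl and give the target without ionising the C8–O bond.

Compound list
1 | (4R,6R)-4-hydroxy-2,2,6-trimethylcyclohexan-1-one ((4R,6R)-actinol) | O=C1C(C)(C)C[C@H](O)C[C@H]1C | starting material
2 | (4R,6R)-4-[(tert-butyldimethylsilyl)oxy]-2,2,6-trimethylcyclohexan-1-one | O=C1C(C)(C)C[C@H](O[Si](C)(C)C(C)(C)C)C[C@H]1C | intermediate
3 | lithium (4R)-4-[(tert-butyldimethylsilyl)oxy]-2,6,6-trimethylcyclohex-1-en-1-olate (lithium enolate of 2) | CC1=C(O[Li])C(C)(C)C[C@H](O[Si](C)(C)C(C)(C)C)C1 | intermediate (not isolated)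
4 | (4R)-4-[(tert-butyldimethylsilyl)oxy]-2,6,6-trimethylcyclohex-1-en-1-yl trifluoromethanesulfonate | CC1=C(OS(=O)(=O)C(F)(F)F)C(C)(C)C[C@H](O[Si](C)(C)C(C)(C)C)C1 | intermediate
5 | methyl (4R)-4-[(tert-butyldimethylsilyl)oxy]-2,6,6-trimethylcyclohex-1-ene-1-carboxylate | CC1=C(C(=O)OC)C(C)(C)C[C@H](O[Si](C)(C)C(C)(C)C)C1 | intermediate
6 | [(4R)-4-[(tert-butyldimethylsilyl)oxy]-2,6,6-trimethylcyclohex-1-en-1-yl]methanol | CC1=C(CO)C(C)(C)C[C@H](O[Si](C)(C)C(C)(C)C)C1 | intermediate
7 | [(1R,4S,6R)-4-[(tert-butyldimethylsilyl)oxy]-2,2,6-trimethyl-7-oxabicyclo[4.1.0]heptan-1-yl]methanol | OC[C@]12C(C)(C)C[C@H](O[Si](C)(C)C(C)(C)C)C[C@@]1(C)O2 | intermediate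
8 | (1S,4S,6R)-4-[(tert-butyldimethylsilyl)oxy]-2,2,6-trimethyl-7-oxabicyclo[4.1.0]heptane-1-carbaldehyde | O=C[C@]12C(C)(C)C[C@H](O[Si](C)(C)C(C)(C)C)C[C@@]1(C)O2 | intermediate
9 | tert-butyl{[(1R,3S,6R)-6-ethynyl-1,5,5-trimethyl-7-oxabicyclo[4.1.0]heptan-3-yl]oxy}dimethylsilane (ethynyl oxirane) | C#C[C@]12C(C)(C)C[C@H](O[Si](C)(C)C(C)(C)C)C[C@@]1(C)O2 | intermediate
10 | ethyl acetoacetate | CCOC(=O)CC(C)=O | starting material
11 | ethyl (2E)-3-{[(trifluoromethyl)sulfonyl]oxy}but-2-enoate | CCOC(=O)/C=C(\C)OS(=O)(=O)C(F)(F)F | intermediate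
12 | ethyl (2E)-5-[(1R,4S,6R)-4-[(tert-butyldimethylsilyl)oxy]-2,2,6-trimethyl-7-oxabicyclo[4.1.0]heptan-1-yl]-3-methylpent-2-en-4-ynoate | CCOC(=O)/C=C(\C)C#C[C@]12C(C)(C)C[C@H](O[Si](C)(C)C(C)(C)C)C[C@@]1(C)O2 | intermediate
13 | ethyl (2E)-5-[(2R,4S)-4-[(tert-butyldimethylsilyl)oxy]-2-hydroxy-2,6,6-trimethylcyclohexylidene]-3-methylpenta-2,4-dienoate, (S) allene axis | CCOC(=O)/C=C(C)/C=[C@]=C1C(C)(C)C[C@H](O[Si](C)(C)C(C)(C)C)C[C@@]1(C)O | intermediate
14 | alkenylgold intermediate (15 carrying AuPPh3 at C7, the furan C3 position) | CCOC(=O)/C=C(C)/[C@H]1C([Au-][P+](c3ccccc3)(c3ccccc3)c3ccccc3)=C2C(C)(C)C[C@H](O[Si](C)(C)C(C)(C)C)C[C@@]2(C)O1 | intermediate (not isolated)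
15 | ethyl (2E)-3-[(2R,6S,7aR)-6-[(tert-butyldimethylsilyl)oxy]-4,4,7a-trimethyl-2,4,5,6,7,7a-hexahydro-1-benzofuran-2-yl]but-2-enoate | CCOC(=O)/C=C(C)/[C@H]1C=C2C(C)(C)C[C@H](O[Si](C)(C)C(C)(C)C)C[C@@]2(C)O1 | intermediate
16 | (2E)-3-[(2R,6S,7aR)-6-[(tert-butyldimethylsilyl)oxy]-4,4,7a-trimethyl-2,4,5,6,7,7a-hexahydro-1-benzofuran-2-yl]but-2-en-1-ol | OC/C=C(C)/[C@H]1C=C2C(C)(C)C[C@H](O[Si](C)(C)C(C)(C)C)C[C@@]2(C)O1 | intermediate
17 | (2E)-3-[(2R,6S,7aR)-6-[(tert-butyldimethylsilyl)oxy]-4,4,7a-trimethyl-2,4,5,6,7,7a-hexahydro-1-benzofuran-2-yl]but-2-enal | O=C/C=C(C)/[C@H]1C=C2C(C)(C)C[C@H](O[Si](C)(C)C(C)(C)C)C[C@@]2(C)O1 | intermediate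
18 | (2E,4E,6E)-2,7-dimethylocta-2,4,6-trienedial (C10 dialdehyde) | O=C/C(C)=C/C=C/C=C(C)/C=O | starting material
19 | triethyl phosphonoacetate | CCOC(=O)CP(=O)(OCC)OCC | starting material
20 | sodium salt of the carbanion of triethyl phosphonoacetate | [Na+].CCOC(=O)[CH-]P(=O)(OCC)OCC | intermediate (not isolated)
21 | ethyl (2E,4E,6E,8E)-4,9-dimethyl-10-oxodeca-2,4,6,8-tetraenoate | CCOC(=O)/C=C/C(C)=C/C=C/C=C(C)/C=O | intermediate
22 | ethyl (2E,4E,6E,8E)-10-hydroxy-4,9-dimethyldeca-2,4,6,8-tetraenoate | CCOC(=O)/C=C/C(C)=C/C=C/C=C(C)/CO | intermediate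
23 | [(2E,4E,6E,8E)-10-ethoxy-2,7-dimethyl-10-oxodeca-2,4,6,8-tetraen-1-yl]triphenylphosphonium bromide | CCOC(=O)/C=C/C(C)=C/C=C/C=C(C)/C[P+](c1ccccc1)(c1ccccc1)c1ccccc1.[Br-] | intermediate
24 | phosphorus ylide of 23 | CCOC(=O)/C=C/C(C)=C/C=C/C=C(C)/[CH-][P+](c1ccccc1)(c1ccccc1)c1ccccc1 | intermediate (not isolated)
25 | ethyl (2E,4E,6E,8E,10E,12E)-13-[(2R,6S,7aR)-6-[(tert-butyldimethylsilyl)oxy]-4,4,7a-trimethyl-2,4,5,6,7,7a-hexahydro-1-benzofuran-2-yl]-4,9-dimethyltetradeca-2,4,6,8,10,12-hexaenoate | CC(/C=C/C=C(\C)[C@H]1C=C2C(C)(C)C[C@H](O[Si](C)(C)C(C)(C)C)C[C@@]2(C)O1)=C\C=C\C=C(C)\C=C\C(=O)OCC | intermediate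
26 | (2E,4E,6E,8E,10E,12E)-13-[(2R,6S,7aR)-6-[(tert-butyldimethylsilyl)oxy]-4,4,7a-trimethyl-2,4,5,6,7,7a-hexahydro-1-benzofuran-2-yl]-4,9-dimethyltetradeca-2,4,6,8,10,12-hexaen-1-ol | CC(/C=C/C=C(\C)[C@H]1C=C2C(C)(C)C[C@H](O[Si](C)(C)C(C)(C)C)C[C@@]2(C)O1)=C\C=C\C=C(C)\C=C\CO | intermediate
27 | (2E,4E,6E,8E,10E,12E)-13-[(2R,6S,7aR)-6-hydroxy-4,4,7a-trimethyl-2,4,5,6,7,7a-hexahydro-1-benzofuran-2-yl]-4,9-dimethyltetradeca-2,4,6,8,10,12-hexaen-1-ol (CNP0263491.1) | CC(/C=C/C=C(\C)[C@H]1C=C2C(C)(C)C[C@H](O)C[C@@]2(C)O1)=C\C=C\C=C(C)\C=C\CO | target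

Total step count: 19. Longest linear sequence: 15 steps (steps 1–7, 9–13 and 17–19, from 1).

Steps most likely to fail

1. Step 10 (anti hydrogenolysis of the alkynyl epoxide). The anti course may leak if the allenylpalladium axis is scrambled by exchange with a second zerovalent palladium centre before hydride transfer, or hydride may be delivered at C6 to give an alkyne. The fallback replaces palladium by a copper hydride on a substrate without the enoate; it sets out from 9 and 11 and comes back at 16. The ester of 11 is reduced (iBu2AlH, CH2Cl2, −78 °C) to (2E)-4-hydroxybut-2-en-2-yl trifluoromethanesulfonate F1. Sonogashira coupling of F1 with 9 (Pd(PPh3)4, CuI, Et3N, THF) should give the epoxy enynol F2. An NHC–copper hydride SN2′ reduction ((IPr)CuCl, NaOtBu, MeSiH(OEt)2, toluene, 0 °C, aqueous NaOH work-up) proceeds by syn hydrocupration of the alkyne and anti β-alkoxide elimination and should give the allenediol F3 with the same (S) axis. The gold conditions of step 11 then convert F3 directly into 16, so step 12 is not needed.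

2. Step 11 (key step). Activation of the electron-poor vinylallene may be sluggish, or the axis-to-centre transfer may erode through reversible ionisation of the C8–O bond at the Lewis-acidic metal. The fallback is a stoichiometric electrophile-induced closure followed by removal of the electrophile; it sets out from 13 and comes back at 15. NIS (CH2Cl2, 0 °C) should give the iodo-dihydrofuran ester F4 by the same in-plane attack of O5 on C8, and radical hydrodeiodination (Bu3SnH, AIBN, toluene, 80 °C) then gives 15.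

3. Step 17 (Wittig coupling). The (E)-selectivity at C11=C12 may be incomplete, and the alkoxide base may deprotonate enal 17 at the γ-position C8 and erode that stereocentre. The fallback is a Horner–Wadsworth–Emmons coupling with a less basic phosphonate carbanion; it sets out from 22 and comes back at 25. PBr3 (Et2O, −20 °C) converts 22 into the allylic bromide F5, Arbuzov reaction with P(OEt)3 (90 °C) gives the phosphonate F6, and its sodium salt (NaN(SiMe3)2, THF, −78 °C) is condensed with 17 to give 25.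

Further compounds
F1 | step 10 | (2E)-4-hydroxybut-2-en-2-yl trifluoromethanesulfonate | OC/C=C(\C)OS(=O)(=O)C(F)(F)F
F2 | step 10 | (2E)-5-[(1R,4S,6R)-4-[(tert-butyldimethylsilyl)oxy]-2,2,6-trimethyl-7-oxabicyclo[4.1.0]heptan-1-yl]-3-methylpent-2-en-4-yn-1-ol | OC/C=C(\C)C#C[C@]12C(C)(C)C[C@H](O[Si](C)(C)C(C)(C)C)C[C@@]1(C)O2
F3 | step 10 | (1R,5S)-5-[(tert-butyldimethylsilyl)oxy]-2-[(3E)-5-hydroxy-3-methylpenta-1,3-dien-1-ylidene]-1,3,3-trimethylcyclohexan-1-ol, (S) allene axis | OC/C=C(C)/C=[C@]=C1C(C)(C)C[C@H](O[Si](C)(C)C(C)(C)C)C[C@@]1(C)O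
F4 | step 11 | ethyl (2E)-3-[(2S,6S,7aR)-6-[(tert-butyldimethylsilyl)oxy]-3-iodo-4,4,7a-trimethyl-2,4,5,6,7,7a-hexahydro-1-benzofuran-2-yl]but-2-enoate (same spatial arrangement at C8 as 15) | CCOC(=O)/C=C(C)/[C@H]1C(I)=C2C(C)(C)C[C@H](O[Si](C)(C)C(C)(C)C)C[C@@]2(C)O1
F5 | step 17 | ethyl (2E,4E,6E,8E)-10-bromo-4,9-dimethyldeca-2,4,6,8-tetraenoate | CCOC(=O)/C=C/C(C)=C/C=C/C=C(C)/CBr
F6 | step 17 | ethyl (2E,4E,6E,8E)-10-(diethoxyphosphoryl)-4,9-dimethyldeca-2,4,6,8-tetraenoate | CCOC(=O)/C=C/C(C)=C/C=C/C=C(C)/CP(=O)(OCC)OCC
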